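## Structural features

The target 8 is a 2,5-disubstituted 1H-pyrrole: one aromatic five-membered ring whose C2 carries a formyl group and whose C5 carries an unbranched henicosyl (C21) chain bonded through C1', with N1 left as NH. There is no second ring, no stereocentre and no double-bond geometry, so no stereocentres stand next to each other and nothing stereochemical has to be controlled. The fragile parts are the acidic, metal-binding NH, the aldehyde (a vinylogous formamide, yet still reducible and open to nucleophiles) and the π-rich ring, which is sensitive to strong acid and to oxidants. The chain is chemically inert but makes every intermediate waxy and poorly soluble in polar media. The real difficulty is attaching one long, odd-numbered primary alkyl group to C5 alone, beside NH and in the presence of CHO, from affordable material. C21 halides, alkenes and alkynes are speciality chemicals, whereas the even-numbered C22 acid 1 is a bulk fatty acid. The key step exploits exactly this: the C5–C1' bond joins an sp2 ring carbon to a primary sp3 carbon, and C1' with the twenty carbons behind it is the chain of 1 without its carboxyl carbon, while the bromine of 4 already marks C5 as the only site.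

## Logic of the disconnections

8 ⇒ 7. The N1–H bond is replaced by an N1–C(=O) carbamate bond. The reason is that a free NH would be deprotonated, would bind nickel and would quench organometallic intermediates. The acyl group also lowers the electron density of the ring. Nothing is gained in skeleton, but the coupling becomes feasible. The demand on the forward step is removal of the tert-butoxycarbonyl group without acid, reductant or heat that could touch the aldehyde; a catalytic alkoxide suffices because the 2-formylpyrrolide is a good leaving group.

7 ⇒ 3 + 6. The C5–C1' bond is cut, the only skeletal bond not already present in a purchasable piece. This separates a five-carbon heteroaromatic fragment carrying all the functionality from a pure hydrocarbon chain, and lets the chain arrive as a C1' radical released by loss of the carboxyl carbon. The route becomes convergent, with each half one step from catalogue compounds. The forward step must generate the primary radical no faster than the heteroaryl nickel species that captures it, must leave aldehyde and carbamate alone, and takes its site selectivity from the single carbon–halogen bond.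

3 ⇒ 1 + 2. The acyl C–O bond of the active ester is cut, because the N-acyloxyphthalimide is the one-electron acceptor that triggers decarboxylation. Two commodity chemicals result. The forward dehydrative coupling must go to completion despite the low solubility of 1 and give a product that can be purified by crystallisation.

6 ⇒ 4 + 5. The N1–C(=O) bond is cut. The forward acylation of a weakly nucleophilic nitrogen flanked by Br and CHO needs nucleophilic catalysis, and the product must be handled without acid and away from light.

## Other disconnections considered

Alternative 1: The cut is the N1–C5 bond of the ring, with C2 at the ester oxidation level. In the forward key step the azidodienoate A1, methyl (2Z,4E)-2-azidohexacosa-2,4-dienoate, would lose N2 under Rh2(O2CC3F7)4 or ZnI2 catalysis. The nitrogen, as a metal nitrenoid or by way of a 2H-azirine, would bond to the diene terminus and give the pyrrole ester A2, methyl 5-henicosyl-1H-pyrrole-2-carboxylate (a vinylogous Hemetsberger closure).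
- In its favour: the 2,5-pattern is fixed by construction, no nitrogen protecting group is needed, and the ring closure is unimolecular and mild.
- Against it: A1 would have to be made by condensing an azidoacetate ester with the enal A3, (2E)-tetracos-2-enal, which itself needs a separate preparation. Low-molecular-weight azides and a thermally labile dienyl azide must be handled. A2 is at the wrong oxidation level, so it must be reduced to the carbinol A4, (5-henicosyl-1H-pyrrol-2-yl)methanol, which ionises easily to an azafulvene and oligomerises, and then re-oxidised with MnO2 to 8.
- Comparison: on regiochemical certainty the two plans are equal. On protecting groups and on mechanistic simplicity the alternative is the better, since its key step has no competing bimolecular pathways to balance. On step economy and carbon supply the chosen plan is better: four operations from 1 against roughly six or seven.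

Alternative 2: The cut is the C3–C4 bond of the ring after opening both C–N bonds in the Paal–Knorr sense. In the forward direction the kinetic enolates of tricosan-2-one A5 and 1,1-dimethoxypropan-2-one A6 would be joined through a diisopropylsilyl tether to the unsymmetrical bis-enol ether A7. (NH4)2Ce(NO3)6 buffered with NaHCO3 would oxidise one enol ether to a radical cation that attacks the other across the tether. A second oxidation and loss of silicon would give the diketone A8, 1,1-dimethoxyhexacosane-2,5-dione. Condensation with an ammonium salt would give the acetal pyrrole A9, and mild acid would release 8.
- In its favour: the tether enforces hetero-coupling, the aldehyde travels as an acetal at the right oxidation level, and neither nitrogen protection nor a nickel catalyst is needed. All 22 carbons of 1 are kept, the carboxyl carbon becoming C5; on atom use this is better than a decarboxylative plan.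
- Against it: A5 must first be made from 1. Two regioselective enolisations are required, and A6 has a second acidic position. A7 is hydrolytically labile and has two unsubstituted enol termini, which give poorly stabilised radical cations. More than two equivalents of a tetravalent cerium salt are consumed, and that salt can also strip dimethyl acetals.
- Comparison: the heteroselectivity through the tether is as secure as the site selectivity through the bromide, so the plans are equal there. The alternative is longer (about five or six operations) and its key step is the less predictable for this substitution pattern.

Alternative 3: The cut is the C1'–C2' bond after adding a C1'=C2' double bond retrosynthetically. In the forward key step the ylide A11, icosylidenetriphenylphosphorane, generated from its C20 phosphonium salt, would olefinate one of the two equivalent formyl groups of A10, 1H-pyrrole-2,5-dicarbaldehyde. This would give the alkene A12, 5-[(1Z)-henicos-1-en-1-yl]-1H-pyrrole-2-carbaldehyde, and hydrogenation of the alkene would give 8.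
- In its favour: the aldehyde is present at the right oxidation level from the start, the chain comes from an even-numbered C20 halide, and the alkene geometry is irrelevant. The sequence is three operations, one fewer in total than the chosen plan with the same longest linear sequence, so on step count it is the better.
- Against it: the acidic NH of A10 consumes basic ylide, and the resulting pyrrolide is a poorer electrophile. Mono-olefination rests only on the lower electrophilicity of the remaining formyl group, so double olefination and unreacted dialdehyde are to be expected. A10 is costly, Ph3P=O must be separated from a waxy product, and the hydrogenation must spare the formyl group.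
- Comparison: the chosen plan fixes mono-functionalisation structurally through one C–Br bond, whereas this alternative relies on a reactivity difference. Mechanistically the Wittig step is simpler and needs no transition metal, which is a point in its favour.

Key step: step 3

Assumption: 8 has no stereogenic element; 1, 2, 4 and 5 are taken as purchasable, and 3 is isolated so that carbodiimide residues do not reach the nickel catalyst.

## Route

Step 1
Reactants: 1 docosanoic acid (behenic acid); 2 N-hydroxyphthalimide
Product: 3 1,3-dioxoisoindolin-2-yl docosanoate
Conditions: iPrN=C=NiPr (1.1 equiv), DMAP (0.1 equiv), CH2Cl2/THF 1:1, 35 °C to rt; recrystallisation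
Reagents that add atoms: none
Why: Steglich-type carbodiimide esterification of an unhindered primary acid with an acidic N-hydroxy imide; warm THF keeps the fatty acid in solution and the crystalline active ester is freed from urea without chromatography.

Step 2
Reactants: 4 5-bromo-1H-pyrrole-2-carbaldehyde; 5 di-tert-butyl dicarbonate
Product: 6 tert-butyl 2-bromo-5-formyl-1H-pyrrole-1-carboxylate
Conditions: 5 (1.2 equiv), DMAP (0.1 equiv), MeCN, rt, dark; filtration through neutral alumina
Reagents that add atoms: none
Why: DMAP-catalysed N-acylation of a pyrrole whose NH is acidified by the 2-formyl group, the standard way to N-tert-butoxycarbonyl 2-acylpyrroles; the aldehyde and the C–Br bond are inert to these conditions.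

Step 3
Reactants: 3 1,3-dioxoisoindolin-2-yl docosanoate; 6 tert-butyl 2-bromo-5-formyl-1H-pyrrole-1-carboxylate
Product: 7 tert-butyl 2-formyl-5-henicosyl-1H-pyrrole-1-carboxylate
Conditions: NiBr2(MeOCH2CH2OMe) (10 mol %), 4,4'-di-tert-butyl-2,2'-bipyridine (10 mol %), Zn dust (2.5 equiv, no silyl chloride activator), N,N-dimethylacetamide (DMA)/THF 2:1, 30 °C, Ar; 3 (1.5 equiv) added over 4 h
Reagents that add atoms: none
Why: This is a nickel-catalysed decarboxylative cross-electrophile coupling of a redox-active ester with a heteroaryl bromide, a known reaction type for N-acyloxyphthalimides and (hetero)aryl halides. Zinc reduces the divalent nickel precatalyst to a zerovalent bipyridine complex, which inserts into the C5–Br bond of 6 to give a pyrrolyl bromide complex of divalent nickel; the 2-formyl and N-carbamate groups make the halide electron-poor and this insertion fast. A low-valent nickel species passes one electron to 3, whose radical anion fragments to phthalimide anion, CO2 and the primary henicosyl radical. The radical is captured at the pyrrolyl nickel centre to reach trivalent nickel, and reductive elimination forms the C5–C1' bond and leaves monovalent nickel bromide, which zinc returns to the cycle. No ring is closed and no stereocentre is formed. The selectivity needed is cross-coupling over homocoupling of 6, dimerisation or hydrogen abstraction of the radical, and protodebromination; it is secured by dosing 3 slowly and in excess so that radical formation never outruns oxidative addition, while the single C–Br bond fixes the site at C5. The aldehyde should survive because an alkyl radical does not add productively to a carbonyl carbon and unactivated zinc in DMA does not reduce this vinylogous formamide, and the carbamate should survive the near-neutral medium at 30 °C. THF as co-solvent keeps the waxy ester 3 and product 7 dissolved.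

Step 4
Reactants: 7 tert-butyl 2-formyl-5-henicosyl-1H-pyrrole-1-carboxylate
Product: 8 5-henicosyl-1H-pyrrole-2-carbaldehyde
Conditions: NaOMe (0.2 equiv), MeOH/THF 1:1, rt; aq. NH4Cl
Reagents that add atoms: none
Why: Methanolysis of an activated N-acylpyrrole carbamate (acyl transfer to methoxide); the 2-formylpyrrolide is a good leaving group and is reprotonated by methanol, so the base is catalytic, and the aldehyde has no α-hydrogen and forms only a reversible hemiacetal.

## Compound list

1 | docosanoic acid (behenic acid) | `CCCCCCCCCCCCCCCCCCCCCC(=O)O` | starting material
2 | N-hydroxyphthalimide | `O=C1c2ccccc2C(=O)N1O` | starting material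
3 | 1,3-dioxoisoindolin-2-yl docosanoate | `CCCCCCCCCCCCCCCCCCCCCC(=O)ON1C(=O)c2ccccc2C1=O` | intermediate
4 | 5-bromo-1H-pyrrole-2-carbaldehyde | `O=Cc1ccc(Br)[nH]1` | starting material
5 | di-tert-butyl dicarbonate | `CC(C)(C)OC(=O)OC(=O)OC(C)(C)C` | starting material
6 | tert-butyl 2-bromo-5-formyl-1H-pyrrole-1-carboxylate | `O=Cc1ccc(Br)n1C(=O)OC(C)(C)C` | intermediate
7 | tert-butyl 2-formyl-5-henicosyl-1H-pyrrole-1-carboxylate | `CCCCCCCCCCCCCCCCCCCCCc1ccc(C=O)n1C(=O)OC(C)(C)C` | intermediate
8 | 5-henicosyl-1H-pyrrole-2-carbaldehyde | `CCCCCCCCCCCCCCCCCCCCCc1ccc(C=O)[nH]1` | target

## Step count and least certain steps

Total step count: 4. Longest linear sequence: 3 (step 1 or step 2, then steps 3 and 4).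

Step 3 (key step). The most likely failure is a mismatch of rates. A bromide adds to zerovalent nickel more slowly than an iodide, so the redox-active ester may be consumed by radical dimerisation and hydrogen abstraction before the heteroaryl nickel species is available. Homocoupling or protodebromination of the heteroaryl partner, premature loss of the carbamate under Lewis-acidic zinc salts, and reductive chemistry at the aldehyde are further risks. Any carbamate lost after the coupling is harmless, since step 4 removes it anyway. Fallback, from 1 and 6, rejoining at 7: a Hunsdiecker-type iododecarboxylation of 1 (PhI(OAc)2, I2, visible light, cyclohexane, reflux) would give 1-iodohenicosane F1. Zinc insertion (Zn dust activated with 1,2-dibromoethane, LiCl, THF, 40 °C) would give henicosylzinc iodide F2. A Negishi coupling of F2 with 6 (Pd(OAc)2, 2-dicyclohexylphosphino-2',6'-dimethoxybiphenyl, THF, rt to 50 °C) would form the same C5–C1' bond by two-electron transmetalation and return to the route at 7. Alkylzinc halides do not add to aldehydes under these conditions.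

Step 2. The risks are incomplete acylation of a hindered, weakly nucleophilic nitrogen between Br and CHO, loss of the carbamate on acidic supports, and light- or acid-induced decomposition of the bromopyrrole. Fallback, from 4, rejoining at 8: deprotonation and sulfonylation (NaH, 4-methylbenzenesulfonyl chloride, THF, 0 °C) would give 5-bromo-1-(4-methylbenzenesulfonyl)-1H-pyrrole-2-carbaldehyde F3, a more robust and equally electron-poor partner. Coupling with 3 under the conditions of step 3 would give 5-henicosyl-1-(4-methylbenzenesulfonyl)-1H-pyrrole-2-carbaldehyde F4, and aqueous LiOH in THF at 40 °C would cleave the sulfonamide and rejoin the route at 8.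

Step 4. The risks are incomplete cleavage because the C21 substrate is poorly soluble in a methanolic medium, and slow base-mediated degradation of the aldehyde on prolonged exposure. Fallback, from 7, rejoining at 8: base-free thermolysis (neat or in diphenyl ether, 170–180 °C, N2) fragments the tert-butyl carbamate at the O–C(CH3)3 bond with loss of 2-methylpropene and CO2 instead of attacking the carbonyl group. No new compound arises on this path (entry F0).

Step 1. The risks are incomplete conversion of the sparingly soluble fatty acid and rearrangement of the activated acid to an unreactive N-acylurea. Fallback, from 1, rejoining at 3: oxalyl chloride with catalytic DMF in CH2Cl2/toluene at 40 °C would give docosanoyl chloride F5, which would acylate 2 in THF with Et3N at 0 °C to rt to give 3.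

## Further compounds

F1 | step 3 | 1-iodohenicosane | `CCCCCCCCCCCCCCCCCCCCCI`
F2 | step 3 | henicosylzinc iodide | `CCCCCCCCCCCCCCCCCCCCC[Zn]I`
F3 | step 2 | 5-bromo-1-(4-methylbenzenesulfonyl)-1H-pyrrole-2-carbaldehyde | `O=Cc1ccc(Br)n1S(=O)(=O)c1ccc(C)cc1`
F4 | step 2 | 5-henicosyl-1-(4-methylbenzenesulfonyl)-1H-pyrrole-2-carbaldehyde | `CCCCCCCCCCCCCCCCCCCCCc1ccc(C=O)n1S(=O)(=O)c1ccc(C)cc1`
F0 | step 4 | none | none
F5 | step 1 | docosanoyl chloride | `CCCCCCCCCCCCCCCCCCCCCC(=O)Cl`
A1 | alternative 1 | methyl (2Z,4E)-2-azidohexacosa-2,4-dienoate | `CCCCCCCCCCCCCCCCCCCCC/C=C/C=C(\N=[N+]=[N-])C(=O)OC`
A2 | alternative 1 | methyl 5-henicosyl-1H-pyrrole-2-carboxylate | `CCCCCCCCCCCCCCCCCCCCCc1ccc(C(=O)OC)[nH]1`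
A3 | alternative 1 | (2E)-tetracos-2-enal | `CCCCCCCCCCCCCCCCCCCCC/C=C/C=O`
A4 | alternative 1 | (5-henicosyl-1H-pyrrol-2-yl)methanol | `CCCCCCCCCCCCCCCCCCCCCc1ccc(CO)[nH]1`
A5 | alternative 2 | tricosan-2-one | `CCCCCCCCCCCCCCCCCCCCCC(C)=O`
A6 | alternative 2 | 1,1-dimethoxypropan-2-one | `COC(OC)C(C)=O`
A7 | alternative 2 | [(3,3-dimethoxyprop-1-en-2-yl)oxy]di(propan-2-yl)(tricos-1-en-2-yloxy)silane | `C=C(CCCCCCCCCCCCCCCCCCCCC)O[Si](C(C)C)(C(C)C)OC(=C)C(OC)OC`
A8 | alternative 2 | 1,1-dimethoxyhexacosane-2,5-dione | `COC(OC)C(=O)CCC(=O)CCCCCCCCCCCCCCCCCCCCC`
A9 | alternative 2 | 2-(dimethoxymethyl)-5-henicosyl-1H-pyrrole | `CCCCCCCCCCCCCCCCCCCCCc1ccc(C(OC)OC)[nH]1`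
A10 | alternative 3 | 1H-pyrrole-2,5-dicarbaldehyde | `O=Cc1ccc(C=O)[nH]1`
A11 | alternative 3 | icosylidenetriphenylphosphorane | `CCCCCCCCCCCCCCCCCCCC=P(c1ccccc1)(c1ccccc1)c1ccccc1`
A12 | alternative 3 | 5-[(1Z)-henicos-1-en-1-yl]-1H-pyrrole-2-carbaldehyde | `CCCCCCCCCCCCCCCCCCC/C=C\c1ccc(C=O)[nH]1`
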